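**Strategy.** Everything rests on the C8–C9 bond of ring B. Anodic oxidation turns a C8=C17 methyl enol ether into a radical cation that is trapped by the C9 end of an allylsilane attached to quaternary C10. This single operation closes ring B as a trans-decalin and installs, trans to each other, the one-carbon branch (C17) on C8 and the two-carbon branch (C11–C12) on C9, the pattern that ring B of the target displays. The precursor is an enantiopure ring A cyclohexane bearing the C5 chain ending in the enol ether (cis to the C10 methyl), the (E)-allylsilane on C10, and the C4 diol as an acetonide.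

Key step: step 12

Assumption: carbon labels C1–C20 follow labdane numbering; in step 3 the antipode of the carbene ligand on Cu(OTf)2 that gives the (7R) enolate 9 is used; enol ethers 20 and 22 are carried as E/Z mixtures at C8=C17, which converge in step 12.

Step 1
Reactants: 1 (2,2-dimethyl-1,3-dioxan-5-yl)methanol
Product: 2 2,2-dimethyl-1,3-dioxane-5-carbaldehyde
Conditions: TEMPO (10 mol%), PhI(OAc)2, CH2Cl2, rt
Reagents that add atoms: none
Why: TEMPO-catalysed oxidation (oxoammonium mechanism) should stop at the aldehyde and, being non-basic, should not trigger β-elimination of the ring oxygen; no stereocentre is formed.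

Step 2
Reactants: 2 2,2-dimethyl-1,3-dioxane-5-carbaldehyde; 3 pent-1-en-3-one
Product: 6 3,3,8-trimethyl-2,4-dioxaspiro[5.5]undec-7-en-9-one, via enamine 4 (not isolated), via keto aldehyde 5 (not isolated)
Conditions: pyrrolidine, 4 Å MS, PhMe, rt; 3, 0 → 50 °C; AcOH/NaOAc/H2O, rt; then KOH, MeOH, rt
Reagents that add atoms: pent-1-en-3-one (compound 3), CCC(=O)C=C
Why: Robinson annulation in its Stork enamine form, in which enamine 4 adds to the vinyl ketone (Michael), hydrolysis gives 5, and the base-mediated aldol condensation can only close a six-membered ring from the ethyl-side α-carbon onto the non-enolisable aldehyde, which places the methyl group on the enone α-carbon (C10) and creates no stereocentre.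

Step 3
Reactants: 6 3,3,8-trimethyl-2,4-dioxaspiro[5.5]undec-7-en-9-one; 7 but-3-en-1-ylmagnesium bromide; 8 formaldehyde
Product: 10 (7R,8R)-7-(but-3-en-1-yl)-8-(hydroxymethyl)-3,3,8-trimethyl-2,4-dioxaspiro[5.5]undecan-9-one, via magnesium enolate 9 (not isolated)
Conditions: Cu(OTf)2 (4 mol%), C2-symmetric 4,5-diphenylimidazolinium chloride (carbene precursor, one antipode, 5 mol%), Et2O, −30 °C, slow addition of 7; then 8 (monomer in THF, from paraformaldehyde), −78 → −40 °C; aq. NH4Cl
Reagents that add atoms: but-3-en-1-ylmagnesium bromide (compound 7), C=CCC[Mg]Br; formaldehyde (compound 8), C=O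
Why: Copper-catalysed asymmetric conjugate addition of a Grignard reagent to an α-methyl cyclohexenone should set C5 under control of the chiral carbene ligand, and the regiodefined tetrasubstituted magnesium enolate 9 should then undergo aldol addition to formaldehyde on the face anti to the new C5 chain, so that C9 ends trans to the chain and the methyl cis, the C10 configuration that a trans ring fusion requires (introducing the methyl group last would give the C10 epimer).

Step 4
Reactants: 10 (7R,8R)-7-(but-3-en-1-yl)-8-(hydroxymethyl)-3,3,8-trimethyl-2,4-dioxaspiro[5.5]undecan-9-one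
Product: 11 (7R,8R)-8-{[(benzyloxy)methoxy]methyl}-7-(but-3-en-1-yl)-3,3,8-trimethyl-2,4-dioxaspiro[5.5]undecan-9-one
Conditions: BOMCl, iPr2NEt, Bu4NI (cat.), CH2Cl2, 0 °C → rt
Reagents that add atoms: benzyl chloromethyl ether (BOMCl), ClCOCc1ccccc1
Why: Alkoxymethylation (BOM ether formation) of the neopentyl alcohol under weakly basic conditions should give a base-stable acetal that prevents retro-aldol loss of formaldehyde in the next step; no stereocentre is affected.

Step 5
Reactants: 11 (7R,8R)-8-{[(benzyloxy)methoxy]methyl}-7-(but-3-en-1-yl)-3,3,8-trimethyl-2,4-dioxaspiro[5.5]undecan-9-one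
Product: 13 (7S,8R)-8-{[(benzyloxy)methoxy]methyl}-7-(but-3-en-1-yl)-3,3,8-trimethyl-2,4-dioxaspiro[5.5]undecane, via hydrazone 12 (not isolated)
Conditions: N2H4·H2O, KOH, diethylene glycol, degassed, Ar, 130 °C then 200 °C
Reagents that add atoms: none
Why: Wolff–Kishner reduction (Huang-Minlon procedure) through hydrazone 12 should remove the C1 carbonyl, since ketal, acetal and the isolated alkene (under argon) tolerate hot base and the quaternary C10 excludes β-elimination and epimerisation.

Step 6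
Reactants: 13 (7S,8R)-8-{[(benzyloxy)methoxy]methyl}-7-(but-3-en-1-yl)-3,3,8-trimethyl-2,4-dioxaspiro[5.5]undecane
Product: 14 [(7S,8R)-7-(but-3-en-1-yl)-3,3,8-trimethyl-2,4-dioxaspiro[5.5]undecan-8-yl]methanol
Conditions: Li, NH3(l)/THF, −78 °C; NH4Cl
Reagents that add atoms: none
Why: Dissolving-metal (Birch-type) cleavage of the benzylic C–O bond should release a hemiformal that loses formaldehyde on work-up, while the unconjugated terminal alkene and the acetonide are not reduced and the stereocentres are untouched.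

Step 7
Reactants: 14 [(7S,8R)-7-(but-3-en-1-yl)-3,3,8-trimethyl-2,4-dioxaspiro[5.5]undecan-8-yl]methanol
Product: 15 (7R,8R)-7-(but-3-en-1-yl)-3,3,8-trimethyl-2,4-dioxaspiro[5.5]undecane-8-carbaldehyde
Conditions: Dess–Martin periodinane, pyridine, CH2Cl2, 0 °C → rt
Reagents that add atoms: none
Why: Dess–Martin oxidation should convert the hindered primary alcohol into the non-enolisable C9 aldehyde under buffered conditions that spare the alkene and the acetonide.

Step 8
Reactants: 15 (7R,8R)-7-(but-3-en-1-yl)-3,3,8-trimethyl-2,4-dioxaspiro[5.5]undecane-8-carbaldehyde; 16 iodoform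
Product: 17 (7S,8R)-7-(but-3-en-1-yl)-8-[(E)-2-iodoethenyl]-3,3,8-trimethyl-2,4-dioxaspiro[5.5]undecane
Conditions: CrCl2, 16, THF/dioxane, 0 °C → rt
Reagents that add atoms: iodoform (compound 16), IC(I)I
Why: Takai olefination, in which the geminal dichromium reagent from iodoform and CrCl2 adds to the aldehyde and eliminates to the (E)-vinyl iodide, should fix the C9=C11 geometry that a Wittig reaction on an α-quaternary aldehyde would not secure.

Step 9
Reactants: 17 (7S,8R)-7-(but-3-en-1-yl)-8-[(E)-2-iodoethenyl]-3,3,8-trimethyl-2,4-dioxaspiro[5.5]undecane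
Product: 18 3-{(7S,8R)-8-[(E)-2-iodoethenyl]-3,3,8-trimethyl-2,4-dioxaspiro[5.5]undecan-7-yl}propanal
Conditions: OsO4 (cat.), NaIO4, 2,6-lutidine, dioxane/H2O, rt
Reagents that add atoms: OsO4, O=[Os](=O)(=O)=O (oxygen carrier); NaIO4, [Na+].[O-]I(=O)(=O)=O (terminal oxidant and oxygen source)
Why: Lemieux–Johnson oxidation (osmium-catalysed dihydroxylation, periodate cleavage) should attack the monosubstituted alkene in preference to the deactivated, hindered vinyl iodide and remove the terminal carbon to leave the C8 aldehyde, the alkene serving as aldehyde mask because no acid-labile mask could be removed beside the acetonide.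

Step 10
Reactants: 18 3-{(7S,8R)-8-[(E)-2-iodoethenyl]-3,3,8-trimethyl-2,4-dioxaspiro[5.5]undecan-7-yl}propanal; 19 (methoxymethyl)triphenylphosphonium chloride
Product: 20 (7S,8R)-8-[(E)-2-iodoethenyl]-7-(4-methoxybut-3-en-1-yl)-3,3,8-trimethyl-2,4-dioxaspiro[5.5]undecane
Conditions: 19, KN(SiMe3)2, THF, 0 °C; then 18, −78 → 0 °C
Reagents that add atoms: (methoxymethyl)triphenylphosphonium chloride (compound 19), COC[P+](c1ccccc1)(c1ccccc1)c1ccccc1.[Cl-]
Why: Wittig methoxymethylenation of the unhindered aldehyde with the preformed ylide should give the C8=C17 enol ether as an E/Z mixture that converges in step 12, and the ylide at low temperature should not dehydrohalogenate the vinyl iodide.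

Step 11
Reactants: 20 (7S,8R)-8-[(E)-2-iodoethenyl]-7-(4-methoxybut-3-en-1-yl)-3,3,8-trimethyl-2,4-dioxaspiro[5.5]undecane; 21 [(trimethylsilyl)methyl]magnesium chloride
Product: 22 trimethyl{(E)-3-[(7S,8S)-7-(4-methoxybut-3-en-1-yl)-3,3,8-trimethyl-2,4-dioxaspiro[5.5]undecan-8-yl]prop-2-en-1-yl}silane
Conditions: 21, Pd(PPh3)4 (5 mol%), THF, rt
Reagents that add atoms: [(trimethylsilyl)methyl]magnesium chloride (compound 21), C[Si](C)(C)C[Mg]Cl
Why: Kumada–Corriu coupling of the (E)-vinyl iodide with the silylmethyl Grignard reagent should proceed with retention of alkene geometry to give the (E)-allylsilane, the enol ether and the acetonide being inert to the reagent.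

Step 12
Reactants: 22 trimethyl{(E)-3-[(7S,8S)-7-(4-methoxybut-3-en-1-yl)-3,3,8-trimethyl-2,4-dioxaspiro[5.5]undecan-8-yl]prop-2-en-1-yl}silane; 23 methanol
Product: 24 (4a'S,5'R,6'S,8a'S)-6'-(dimethoxymethyl)-5'-ethenyl-2,2,4a'-trimethyloctahydro-2'H-spiro[[1,3]dioxane-5,1'-naphthalene]
Conditions: RVC anode, Pt cathode, undivided cell, 0.1 M LiClO4, 2,6-lutidine, MeOH/THF (3:7), constant current (8 mA), 2.2 F/mol, rt
Reagents that add atoms: methanol (compound 23), CO
Why: One-electron oxidation of the electron-rich enol ether at the anode gives a radical cation that is electrophilic at C8 and is attacked by the γ-carbon (C9) of the allylsilane; a second electron is lost, methanol removes the silyl group to leave the C11=C12 vinyl group, and methanol traps the C17 oxocarbenium ion as the dimethyl acetal. The closest known reaction type is the anodic olefin coupling of enol ether radical cations with allylsilanes, which is established for six-membered rings and for bond formation next to a quaternary carbon. Ring B closes in a 6-exo-trig mode, with C17 and C11 both left outside the new ring. C8 is controlled by the chair transition state built on the trans-disposed arms of ring A, in which C17 must lie equatorial to escape the 1,3-diaxial contact with the axial C10 methyl, and C9 is controlled in the same chair by the (E)-allyl unit lying pseudo-equatorial, which puts H9 axial and C11 on the face of the C10 methyl. The step needs the trans-diequatorial C8/C9 relation and oxidation of the enol ether in preference to the allylsilane; the first is secured by the chair anchored on ring A (and C8 can still equilibrate through the aldehyde in step 14), the second by the lower oxidation potential of the enol ether, while 2,6-lutidine keeps the medium neutral for the acetonide.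

Step 13
Reactants: 24 (4a'S,5'R,6'S,8a'S)-6'-(dimethoxymethyl)-5'-ethenyl-2,2,4a'-trimethyloctahydro-2'H-spiro[[1,3]dioxane-5,1'-naphthalene]; 25 3-bromofuran-2(5H)-one
Product: 27 3-{2-[(4a'S,5'R,6'S,8a'S)-6'-(dimethoxymethyl)-2,2,4a'-trimethyloctahydro-2'H-spiro[[1,3]dioxane-5,1'-naphthalen]-5'-yl]ethyl}furan-2(5H)-one, via alkylborane 26 (not isolated)
Conditions: 9-BBN, THF, 0 °C → rt; then 25, PdCl2(dppf) (5 mol%), AsPh3, Cs2CO3, DMF/H2O, rt
Reagents that add atoms: 3-bromofuran-2(5H)-one (compound 25), O=C1OCC=C1Br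
Why: Anti-Markovnikov hydroboration of the monosubstituted alkene with 9-BBN followed by B-alkyl Suzuki–Miyaura coupling of alkylborane 26 with the α-bromo enoate unit of 25 should form the C12–C13 bond under mildly basic conditions that leave both acetals and all stereocentres untouched.

Step 14
Reactants: 27 3-{2-[(4a'S,5'R,6'S,8a'S)-6'-(dimethoxymethyl)-2,2,4a'-trimethyloctahydro-2'H-spiro[[1,3]dioxane-5,1'-naphthalen]-5'-yl]ethyl}furan-2(5H)-one
Product: 28 (1R,2S,4aS,8aS)-5,5-bis(hydroxymethyl)-8a-methyl-1-[2-(2-oxo-2,5-dihydrofuran-3-yl)ethyl]decahydronaphthalene-2-carbaldehyde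
Conditions: 1 M HCl, THF, rt
Reagents that add atoms: water, O
Why: Acid-catalysed hydrolysis should cleave the dimethyl acetal and the isopropylidene ketal in one operation, the C8 formyl group staying (or equilibrating to) equatorial and the butenolide being stable to dilute acid.

Step 15
Reactants: 28 (1R,2S,4aS,8aS)-5,5-bis(hydroxymethyl)-8a-methyl-1-[2-(2-oxo-2,5-dihydrofuran-3-yl)ethyl]decahydronaphthalene-2-carbaldehyde
Product: 29 3-{2-[(1R,2S,4aS,8aS)-2,5,5-tris(hydroxymethyl)-8a-methyldecahydronaphthalen-1-yl]ethyl}furan-2(5H)-one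
Conditions: NaBH4, MeOH, −40 °C
Reagents that add atoms: none
Why: Chemoselective borohydride reduction should reduce the aldehyde much faster than hydride adds to the α-alkyl butenolide at low temperature, giving the C17 alcohol without touching a stereocentre.

**Compound list**

1 | (2,2-dimethyl-1,3-dioxan-5-yl)methanol | CC1(C)OCC(CO)CO1 | starting material
2 | 2,2-dimethyl-1,3-dioxane-5-carbaldehyde | CC1(C)OCC(C=O)CO1 | intermediate
3 | pent-1-en-3-one (ethyl vinyl ketone) | CCC(=O)C=C | starting material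
4 | 1-[(2,2-dimethyl-1,3-dioxan-5-ylidene)methyl]pyrrolidine (enamine of 2) | CC1(C)OCC(=CN2CCCC2)CO1 | intermediate (not isolated)
5 | 2,2-dimethyl-5-(3-oxopentyl)-1,3-dioxane-5-carbaldehyde | CCC(=O)CCC1(C=O)COC(C)(C)OC1 | intermediate (not isolated)
6 | 3,3,8-trimethyl-2,4-dioxaspiro[5.5]undec-7-en-9-one (ring A enone; spiro C6 = C4, C7 = C5, C8 = C10, C9 = C1) | CC1=CC2(CCC1=O)COC(C)(C)OC2 | intermediate
7 | but-3-en-1-ylmagnesium bromide | C=CCC[Mg]Br | starting material
8 | formaldehyde (monomer from paraformaldehyde) | C=O | starting material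
9 | bromomagnesium (7R)-7-(but-3-en-1-yl)-3,3,8-trimethyl-2,4-dioxaspiro[5.5]undec-8-en-9-olate | CC1=C(O[Mg]Br)CCC2(COC(C)(C)OC2)[C@H]1CCC=C | intermediate (not isolated)
10 | (7R,8R)-7-(but-3-en-1-yl)-8-(hydroxymethyl)-3,3,8-trimethyl-2,4-dioxaspiro[5.5]undecan-9-one (butenyl cis to methyl, trans to hydroxymethyl) | C[C@@]1(CO)C(=O)CCC2(COC(C)(C)OC2)[C@H]1CCC=C | intermediate
11 | (7R,8R)-8-{[(benzyloxy)methoxy]methyl}-7-(but-3-en-1-yl)-3,3,8-trimethyl-2,4-dioxaspiro[5.5]undecan-9-one | C[C@@]1(COCOCc2ccccc2)C(=O)CCC2(COC(C)(C)OC2)[C@H]1CCC=C | intermediate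
12 | hydrazone of 11 at the ring ketone (C1) | C[C@@]1(COCOCc2ccccc2)C(=NN)CCC2(COC(C)(C)OC2)[C@H]1CCC=C | intermediate (not isolated)
13 | (7S,8R)-8-{[(benzyloxy)methoxy]methyl}-7-(but-3-en-1-yl)-3,3,8-trimethyl-2,4-dioxaspiro[5.5]undecane | C[C@@]1(COCOCc2ccccc2)CCCC2(COC(C)(C)OC2)[C@H]1CCC=C | intermediate
14 | [(7S,8R)-7-(but-3-en-1-yl)-3,3,8-trimethyl-2,4-dioxaspiro[5.5]undecan-8-yl]methanol | C[C@@]1(CO)CCCC2(COC(C)(C)OC2)[C@H]1CCC=C | intermediate
15 | (7R,8R)-7-(but-3-en-1-yl)-3,3,8-trimethyl-2,4-dioxaspiro[5.5]undecane-8-carbaldehyde | C[C@@]1(C=O)CCCC2(COC(C)(C)OC2)[C@H]1CCC=C | intermediate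
16 | iodoform (triiodomethane) | IC(I)I | starting material
17 | (7S,8R)-7-(but-3-en-1-yl)-8-[(E)-2-iodoethenyl]-3,3,8-trimethyl-2,4-dioxaspiro[5.5]undecane | C[C@@]1(/C=C/I)CCCC2(COC(C)(C)OC2)[C@H]1CCC=C | intermediate
18 | 3-{(7S,8R)-8-[(E)-2-iodoethenyl]-3,3,8-trimethyl-2,4-dioxaspiro[5.5]undecan-7-yl}propanal | C[C@@]1(/C=C/I)CCCC2(COC(C)(C)OC2)[C@H]1CCC=O | intermediate
19 | (methoxymethyl)triphenylphosphonium chloride | COC[P+](c1ccccc1)(c1ccccc1)c1ccccc1.[Cl-] | starting material
20 | (7S,8R)-8-[(E)-2-iodoethenyl]-7-(4-methoxybut-3-en-1-yl)-3,3,8-trimethyl-2,4-dioxaspiro[5.5]undecane (E/Z mixture at the enol ether) | C[C@@]1(/C=C/I)CCCC2(COC(C)(C)OC2)[C@H]1CCC=COC | intermediate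
21 | [(trimethylsilyl)methyl]magnesium chloride | C[Si](C)(C)C[Mg]Cl | starting material
22 | trimethyl{(E)-3-[(7S,8S)-7-(4-methoxybut-3-en-1-yl)-3,3,8-trimethyl-2,4-dioxaspiro[5.5]undecan-8-yl]prop-2-en-1-yl}silane (key-step precursor; E/Z mixture at the enol ether) | C[C@@]1(/C=C/C[Si](C)(C)C)CCCC2(COC(C)(C)OC2)[C@H]1CCC=COC | intermediate
23 | methanol | CO | starting material
24 | (4a'S,5'R,6'S,8a'S)-6'-(dimethoxymethyl)-5'-ethenyl-2,2,4a'-trimethyloctahydro-2'H-spiro[[1,3]dioxane-5,1'-naphthalene] (key-step product) | C[C@@]12CCCC3(COC(C)(C)OC3)[C@H]1CC[C@H](C(OC)OC)[C@H]2C=C | intermediate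
25 | 3-bromofuran-2(5H)-one | O=C1OCC=C1Br | starting material
26 | 9-{2-[(4a'S,5'R,6'S,8a'S)-6'-(dimethoxymethyl)-2,2,4a'-trimethyloctahydro-2'H-spiro[[1,3]dioxane-5,1'-naphthalen]-5'-yl]ethyl}-9-borabicyclo[3.3.1]nonane | C[C@@]12CCCC3(COC(C)(C)OC3)[C@H]1CC[C@H](C(OC)OC)[C@H]2CCB1C2CCCC1CCC2 | intermediate (not isolated)
27 | 3-{2-[(4a'S,5'R,6'S,8a'S)-6'-(dimethoxymethyl)-2,2,4a'-trimethyloctahydro-2'H-spiro[[1,3]dioxane-5,1'-naphthalen]-5'-yl]ethyl}furan-2(5H)-one | C[C@@]12CCCC3(COC(C)(C)OC3)[C@H]1CC[C@H](C(OC)OC)[C@H]2CCC1=CCOC1=O | intermediate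
28 | (1R,2S,4aS,8aS)-5,5-bis(hydroxymethyl)-8a-methyl-1-[2-(2-oxo-2,5-dihydrofuran-3-yl)ethyl]decahydronaphthalene-2-carbaldehyde | C[C@@]12CCCC(CO)(CO)[C@H]1CC[C@H](C=O)[C@H]2CCC1=CCOC1=O | intermediate
29 | 3-{2-[(1R,2S,4aS,8aS)-2,5,5-tris(hydroxymethyl)-8a-methyldecahydronaphthalen-1-yl]ethyl}furan-2(5H)-one (CNP0271381.1) | C[C@@]12CCCC(CO)(CO)[C@H]1CC[C@H](CO)[C@H]2CCC1=CCOC1=O | target

**Step count.** Total: 15 steps. Longest linear sequence: 15 steps (1 → 29); compounds 3, 7, 8, 16, 19, 21, 23 and 25 are purchased.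

**Steps most likely to fail**

Step 12. The radical cation may be captured by methanol before C9 attacks, or the chair may discriminate poorly between the two faces at C9. Fallback: setting out from 22, the enol ether is hydrolysed (oxalic acid on wet silica gel, CH2Cl2, 0 °C) to 4-{(7S,8S)-3,3,8-trimethyl-8-[(E)-3-(trimethylsilyl)prop-1-en-1-yl]-2,4-dioxaspiro[5.5]undecan-7-yl}butanal F1. Ring B is then closed by organo-SOMO catalysis, the known intramolecular α-allylation of aldehydes with allylsilanes (chiral imidazolidinone salt, (NH4)2Ce(NO3)6, NaHCO3, wet DME, −20 °C), in which the enamine radical cation at C8 is attacked by C9, to give (4a'S,5'R,6'S,8a'S)-5'-ethenyl-2,2,4a'-trimethyloctahydro-2'H-spiro[[1,3]dioxane-5,1'-naphthalene]-6'-carbaldehyde F2. Acetalisation (HC(OMe)3, MeOH, 2,2-dimethoxypropane, PPTS) comes back to the route at 24.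

Step 3. Addition at C5, next to the spiro carbon of an α-substituted enone, may be slow enough for 1,2-addition to compete, and enantiofacial control may be incomplete. Fallback: setting out from 6, the addition is run with achiral CuBr·SMe2, which should give enolate 9 together with its mirror image ent-9 F3 and, after the formaldehyde aldol, 10 together with ent-10 F4. Protection as in step 4 gives 11 together with ent-11 F5, and the two enantiomers are separated by preparative chromatography on a chiral stationary phase (the benzyl group provides the UV handle), which comes back to the route at 11.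

Step 13. The bromobutenolide may suffer base-induced ring opening or conjugate addition, and protodeboronation of the alkylborane may outrun transmetallation. Fallback: setting out from 24, the borane 26 is oxidised (NaBO3·4H2O, THF/H2O) to 2-[(4a'S,5'R,6'S,8a'S)-6'-(dimethoxymethyl)-2,2,4a'-trimethyloctahydro-2'H-spiro[[1,3]dioxane-5,1'-naphthalen]-5'-yl]ethan-1-ol F6, which is converted (I2, PPh3, imidazole) into the corresponding 5'-(2-iodoethyl) compound F7. Alkylation of the lithium enolate of 3-(phenylsulfanyl)oxolan-2-one (LiN(SiMe3)2, THF/DMPU) gives the 3-alkyl-3-(phenylsulfanyl)oxolan-2-one F8, oxidation (mCPBA, CH2Cl2, −78 °C) gives the 3-alkyl-3-(benzenesulfinyl)oxolan-2-one F9, and thermal syn-elimination (PhMe, 110 °C) forms the butenolide, which comes back to the route at 27.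

**Further compounds**

F1 | step 12 | 4-{(7S,8S)-3,3,8-trimethyl-8-[(E)-3-(trimethylsilyl)prop-1-en-1-yl]-2,4-dioxaspiro[5.5]undecan-7-yl}butanal | C[C@@]1(/C=C/C[Si](C)(C)C)CCCC2(COC(C)(C)OC2)[C@H]1CCCC=O
F2 | step 12 | (4a'S,5'R,6'S,8a'S)-5'-ethenyl-2,2,4a'-trimethyloctahydro-2'H-spiro[[1,3]dioxane-5,1'-naphthalene]-6'-carbaldehyde | C[C@@]12CCCC3(COC(C)(C)OC3)[C@H]1CC[C@H](C=O)[C@H]2C=C
F3 | step 3 | ent-9, bromomagnesium (7S)-7-(but-3-en-1-yl)-3,3,8-trimethyl-2,4-dioxaspiro[5.5]undec-8-en-9-olate | CC1=C(O[Mg]Br)CCC2(COC(C)(C)OC2)[C@@H]1CCC=C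
F4 | step 3 | ent-10, (7S,8S)-7-(but-3-en-1-yl)-8-(hydroxymethyl)-3,3,8-trimethyl-2,4-dioxaspiro[5.5]undecan-9-one | C[C@]1(CO)C(=O)CCC2(COC(C)(C)OC2)[C@@H]1CCC=C
F5 | step 3 | ent-11, (7S,8S)-8-{[(benzyloxy)methoxy]methyl}-7-(but-3-en-1-yl)-3,3,8-trimethyl-2,4-dioxaspiro[5.5]undecan-9-one | C[C@]1(COCOCc2ccccc2)C(=O)CCC2(COC(C)(C)OC2)[C@@H]1CCC=C
F6 | step 13 | 2-[(4a'S,5'R,6'S,8a'S)-6'-(dimethoxymethyl)-2,2,4a'-trimethyloctahydro-2'H-spiro[[1,3]dioxane-5,1'-naphthalen]-5'-yl]ethan-1-ol | C[C@@]12CCCC3(COC(C)(C)OC3)[C@H]1CC[C@H](C(OC)OC)[C@H]2CCO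
F7 | step 13 | (4a'S,5'R,6'S,8a'S)-6'-(dimethoxymethyl)-5'-(2-iodoethyl)-2,2,4a'-trimethyloctahydro-2'H-spiro[[1,3]dioxane-5,1'-naphthalene] | C[C@@]12CCCC3(COC(C)(C)OC3)[C@H]1CC[C@H](C(OC)OC)[C@H]2CCI
F8 | step 13 | 3-{2-[(4a'S,5'R,6'S,8a'S)-6'-(dimethoxymethyl)-2,2,4a'-trimethyloctahydro-2'H-spiro[[1,3]dioxane-5,1'-naphthalen]-5'-yl]ethyl}-3-(phenylsulfanyl)oxolan-2-one (both epimers at the lactone α-carbon) | C[C@@]12CCCC3(COC(C)(C)OC3)[C@H]1CC[C@H](C(OC)OC)[C@H]2CCC1(Sc2ccccc2)CCOC1=O
F9 | step 13 | 3-(benzenesulfinyl)-3-{2-[(4a'S,5'R,6'S,8a'S)-6'-(dimethoxymethyl)-2,2,4a'-trimethyloctahydro-2'H-spiro[[1,3]dioxane-5,1'-naphthalen]-5'-yl]ethyl}oxolan-2-one (mixture at sulfur and the lactone α-carbon) | C[C@@]12CCCC3(COC(C)(C)OC3)[C@H]1CC[C@H](C(OC)OC)[C@H]2CCC1(S(=O)c2ccccc2)CCOC1=O
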